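**Overview**

- **Cuts** (lactone numbered O1, C2 carbonyl, C3, C4, C5): both phenols are masked as benzyl ethers. The O1–C2 bond is opened to a γ-hydroxy tert-butyl ester, C5 is taken back to an acyl oxazolidinone carbonyl, and last the C3–C4 bond is cut.
- **Enabling feature:** C3 and C4 of the butyrolactone each bear one arylmethyl group. Each is also flanked by a carboxyl-level carbon (C2 carbonyl next to C3, the C5 OCH2 next to C4). The ring is therefore a masked unsymmetrical 2,3-dibenzylsuccinate (guaiacyl and syringyl arms) whose central bond links two enolate α-carbons.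
- **Forward order:** sinapic acid gives the syringyl C6–C3 acyl oxazolidinone and ferulic acid the guaiacyl C6–C3 tert-butyl ester, three steps each. The two lithium enolates are joined oxidatively at their α-carbons. Only then is the one new ring, the lactone, closed by imide reduction and O-acylation.
- **Stereochemistry:** C4 (R) comes from the (S)-4-benzyloxazolidinone during the coupling and is locked when its carbonyl is reduced. C3 (R) comes from base equilibration to the trans lactone under control of C4.

Key step: step 7

Assumption: the coupling of step 7 is taken to control only the imide-side carbon, so 13–17 are carried as unseparated pairs of epimers at the ester-side carbon, their SMILES leave that one atom without a stereo label, and step 10 fixes it.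

**Route**

Step 1
Reactants: 1 sinapic acid
Product: 2 3-(4-hydroxy-3,5-dimethoxyphenyl)propanoic acid
Conditions: H2 (1 atm), 10% Pd/C, MeOH, rt
Reagents that add atoms: none
Why: Heterogeneous catalytic hydrogenation saturates the conjugated cinnamic alkene while arene, phenol and acid are inert, and it is placed before benzylation so that no benzyl ether meets Pd/C and hydrogen at this stage.

Step 2
Reactants: 2 3-(4-hydroxy-3,5-dimethoxyphenyl)propanoic acid
Product: 3 3-(4-benzyloxy-3,5-dimethoxyphenyl)propanoic acid
Conditions: BnBr (1.6 equiv), NaOH (4 equiv), EtOH/H2O, reflux; then aq HCl to pH 2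
Reagents that add atoms: benzyl bromide, BrCc1ccccc1
Why: Williamson ether synthesis on the phenoxide–carboxylate dianion, in which the phenoxide is by far the better nucleophile in the protic medium and any ester formed on the side is saponified by the excess hydroxide, so acidification should deliver the free acid with only the phenol benzylated.

Step 3
Reactants: 3 3-(4-benzyloxy-3,5-dimethoxyphenyl)propanoic acid; 4 (S)-4-benzyloxazolidin-2-one
Product: 6 (S)-4-benzyl-3-[3-(4-benzyloxy-3,5-dimethoxyphenyl)propanoyl]oxazolidin-2-one, via mixed pivalic anhydride 5 (not isolated)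
Conditions: PivCl, Et3N, THF, −20 °C; then LiCl, 4, −20 °C → rt
Reagents that add atoms: pivaloyl chloride, CC(C)(C)C(=O)Cl (its acyl group is held only by 5 and leaves again on the way to 6)
Why: Mixed-anhydride N-acylation of an oxazolidinone, in which the LiCl/Et3N pair makes the carbamate nitrogen nucleophilic enough to attack the unhindered carbonyl of 5 rather than the pivaloyl carbonyl, and the stereocentre of 4 is not involved.

Step 4
Reactants: 7 ferulic acid
Product: 8 3-(4-hydroxy-3-methoxyphenyl)propanoic acid
Conditions: H2 (1 atm), 10% Pd/C, MeOH, rt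
Reagents that add atoms: none
Why: Catalytic hydrogenation of the cinnamic double bond, as in step 1, leaves the arene, the phenol and the acid unchanged.

Step 5
Reactants: 8 3-(4-hydroxy-3-methoxyphenyl)propanoic acid
Product: 9 3-(4-benzyloxy-3-methoxyphenyl)propanoic acid
Conditions: BnBr (1.5 equiv), NaOH (4 equiv), EtOH/H2O, reflux; then aq HCl to pH 2
Reagents that add atoms: benzyl bromide, BrCc1ccccc1
Why: Williamson ether synthesis on the dianion as in step 2, here on a less hindered guaiacyl phenoxide, so that no free phenol is left to interfere with esterification or with the later oxidant.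

Step 6
Reactants: 9 3-(4-benzyloxy-3-methoxyphenyl)propanoic acid
Product: 10 tert-butyl 3-(4-benzyloxy-3-methoxyphenyl)propanoate
Conditions: Me2NCH(OtBu)2 (3 equiv), toluene, 80 °C
Reagents that add atoms: N,N-dimethylformamide di-tert-butyl acetal, CN(C)C(OC(C)(C)C)OC(C)(C)C
Why: Amide-acetal esterification, in which the acid protonates the acetal and the resulting alkoxyiminium carboxylate ion pair collapses by transfer of the tert-butyl group to the carboxylate oxygen under essentially neutral conditions that spare the benzyl ether and the electron-rich ring.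

Step 7
Reactants: 6 (S)-4-benzyl-3-[3-(4-benzyloxy-3,5-dimethoxyphenyl)propanoyl]oxazolidin-2-one; 10 tert-butyl 3-(4-benzyloxy-3-methoxyphenyl)propanoate
Product: 13 tert-butyl (3R)-4-[(S)-4-benzyl-2-oxooxazolidin-3-yl]-3-(4-benzyloxy-3,5-dimethoxybenzyl)-2-(4-benzyloxy-3-methoxybenzyl)-4-oxobutanoate (both C2 epimers), via imide lithium enolate 11 (not isolated), via ester lithium enolate 12 (not isolated)
Conditions: 6 (1 equiv) + 10 (1.5 equiv), LiN(iPr)2 (commercial solution, 2.6 equiv), THF, −78 °C; then Fe(acac)3 (2.6 equiv) in THF, −78 °C → rt; 1 M HCl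
Reagents that add atoms: lithium diisopropylamide, [Li+].CC(C)[N-]C(C)C (lithium in 11 and 12 only; no reagent atom stays in 13)
Why: Lithium diisopropylamide turns both carbonyl partners into their lithium enolates, trivalent iron then presumably removes one electron from the more electron-rich ester enolate 12, the α-ester radical adds to the α-carbon of the chelated imide enolate 11, and a second equivalent of Fe(acac)3 oxidises the resulting radical anion to the neutral 1,4-dicarbonyl compound 13. The closest known reaction type is the intermolecular oxidative heterocoupling of an imide enolate with an ester or ketone enolate by soluble one-electron oxidants of trivalent iron or divalent copper, an established entry to unsymmetrical 2,3-disubstituted succinates. No ring closes, since the only bond made is the one between the two α-carbons, the later lactone C3–C4 bond. The imide-side centre (later C4) is set by the auxiliary: lithium chelation between the enolate oxygen and the ring carbonyl holds the Z-enolate in one plane, the benzyl group of the (S)-oxazolidinone covers one face, and bond formation on the open face, as in an Evans alkylation, gives the R configuration, whereas the ester-side centre (later C3) has no controlling element and is expected as a pair of epimers that step 10 converges. The step needs cross- over homo-coupling, which the unlike oxidation potentials and aggregation states of the two enolate types and the excess of the cheaper ester 10 should secure, and it needs the arenes to stay untouched, which the CH2 spacers and the absence of any free phenol should secure.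

Step 8
Reactants: 13 tert-butyl (3R)-4-[(S)-4-benzyl-2-oxooxazolidin-3-yl]-3-(4-benzyloxy-3,5-dimethoxybenzyl)-2-(4-benzyloxy-3-methoxybenzyl)-4-oxobutanoate (both C2 epimers)
Product: 15 tert-butyl (3R)-3-(4-benzyloxy-3,5-dimethoxybenzyl)-2-(4-benzyloxy-3-methoxybenzyl)-4-hydroxybutanoate (both C2 epimers), via aldehyde 14 (not isolated)
Conditions: LiBH4 (1.5 equiv), MeOH (1.5 equiv), Et2O/THF, 0 °C; aqueous work-up
Reagents that add atoms: none
Why: Reductive cleavage of an N-acyl oxazolidinone by borohydride, in which lithium coordination activates the exocyclic imide carbonyl, hydride addition and loss of the oxazolidinone anion give aldehyde 14 that is reduced at once to the primary alcohol, the hindered tert-butyl ester is inert at 0 °C, and the imide-side stereocentre is retained and can no longer epimerise once its carbonyl neighbour is gone.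

Step 9
Reactants: 15 tert-butyl (3R)-3-(4-benzyloxy-3,5-dimethoxybenzyl)-2-(4-benzyloxy-3-methoxybenzyl)-4-hydroxybutanoate (both C2 epimers)
Product: 17 (4R)-4-(4-benzyloxy-3,5-dimethoxybenzyl)-3-(4-benzyloxy-3-methoxybenzyl)dihydrofuran-2(3H)-one (both C3 epimers), via hydroxy acid 16 (not isolated)
Conditions: CF3CO2H/CH2Cl2 (1:4), 0 °C → rt; aq NaHCO3
Reagents that add atoms: none
Why: Acidolysis of the tert-butyl ester by alkyl–oxygen cleavage gives γ-hydroxy acid 16, which closes by 5-exo-trig attack of the C5 hydroxyl on the carboxyl carbon (acid-catalysed lactonisation), no stereocentre is touched, and aryl benzyl ethers should tolerate dilute trifluoroacetic acid for a short time at or below room temperature.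

Step 10
Reactants: 17 (4R)-4-(4-benzyloxy-3,5-dimethoxybenzyl)-3-(4-benzyloxy-3-methoxybenzyl)dihydrofuran-2(3H)-one (both C3 epimers)
Product: 18 (3R,4R)-4-(4-benzyloxy-3,5-dimethoxybenzyl)-3-(4-benzyloxy-3-methoxybenzyl)dihydrofuran-2(3H)-one
Conditions: DBU (1 equiv), toluene, 60 °C
Reagents that add atoms: none
Why: Base-mediated thermodynamic epimerisation, in which C3 is the only stereocentre with an acidic hydrogen, reversible deprotonation passes through the planar lactone enolate, and reprotonation accumulates the more stable trans isomer in which the two arylmethyl groups avoid each other, so the fixed 4R centre dictates 3R.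

Step 11
Reactants: 18 (3R,4R)-4-(4-benzyloxy-3,5-dimethoxybenzyl)-3-(4-benzyloxy-3-methoxybenzyl)dihydrofuran-2(3H)-one
Product: 19 (3R,4R)-4-(4-hydroxy-3,5-dimethoxybenzyl)-3-(4-hydroxy-3-methoxybenzyl)dihydrofuran-2(3H)-one (target CNP0328745.1)
Conditions: H2 (1 atm), 10% Pd/C, EtOAc/EtOH, rt
Reagents that add atoms: none
Why: Catalytic hydrogenolysis of the two aryl benzyl ethers under neutral conditions frees both phenols, while the lactone, the methyl ethers and the two stereocentres are not affected.

**Compound list**

1 | sinapic acid, (E)-3-(4-hydroxy-3,5-dimethoxyphenyl)prop-2-enoic acid | COc1cc(/C=C/C(=O)O)cc(OC)c1O | starting material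
2 | 3-(4-hydroxy-3,5-dimethoxyphenyl)propanoic acid | COc1cc(CCC(=O)O)cc(OC)c1O | intermediate
3 | 3-(4-benzyloxy-3,5-dimethoxyphenyl)propanoic acid | COc1cc(CCC(=O)O)cc(OC)c1OCc1ccccc1 | intermediate
4 | (S)-4-benzyloxazolidin-2-one | O=C1N[C@@H](Cc2ccccc2)CO1 | starting material
5 | 3-(4-benzyloxy-3,5-dimethoxyphenyl)propanoic pivalic anhydride (not isolated) | COc1cc(CCC(=O)OC(=O)C(C)(C)C)cc(OC)c1OCc1ccccc1 | intermediate
6 | (S)-4-benzyl-3-[3-(4-benzyloxy-3,5-dimethoxyphenyl)propanoyl]oxazolidin-2-one | COc1cc(CCC(=O)N2[C@@H](Cc3ccccc3)COC2=O)cc(OC)c1OCc1ccccc1 | intermediate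
7 | ferulic acid, (E)-3-(4-hydroxy-3-methoxyphenyl)prop-2-enoic acid | COc1cc(/C=C/C(=O)O)ccc1O | starting material
8 | 3-(4-hydroxy-3-methoxyphenyl)propanoic acid | COc1cc(CCC(=O)O)ccc1O | intermediate
9 | 3-(4-benzyloxy-3-methoxyphenyl)propanoic acid | COc1cc(CCC(=O)O)ccc1OCc1ccccc1 | intermediate
10 | tert-butyl 3-(4-benzyloxy-3-methoxyphenyl)propanoate | COc1cc(CCC(=O)OC(C)(C)C)ccc1OCc1ccccc1 | intermediate
11 | lithium Z-enolate of 6, O–Li cis to the arylmethyl group (not isolated) | [Li+].[O-]/C(=C\Cc1cc(OC)c(OCc2ccccc2)c(OC)c1)N1[C@@H](Cc2ccccc2)COC1=O | intermediate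
12 | kinetic lithium enolate of 10, O–Li trans to the arylmethyl group (not isolated) | [Li+].[O-]/C(OC(C)(C)C)=C/Cc1ccc(OCc2ccccc2)c(OC)c1 | intermediate
13 | tert-butyl (3R)-4-[(S)-4-benzyl-2-oxooxazolidin-3-yl]-3-(4-benzyloxy-3,5-dimethoxybenzyl)-2-(4-benzyloxy-3-methoxybenzyl)-4-oxobutanoate, both C2 epimers | O=C(N1[C@@H](Cc2ccccc2)COC1=O)[C@H](Cc1cc(OC)c(OCc2ccccc2)c(OC)c1)C(Cc1ccc(OCc2ccccc2)c(OC)c1)C(=O)OC(C)(C)C | intermediate
14 | tert-butyl (3R)-3-(4-benzyloxy-3,5-dimethoxybenzyl)-2-(4-benzyloxy-3-methoxybenzyl)-4-oxobutanoate, both C2 epimers (not isolated) | O=C[C@H](Cc1cc(OC)c(OCc2ccccc2)c(OC)c1)C(Cc1ccc(OCc2ccccc2)c(OC)c1)C(=O)OC(C)(C)C | intermediate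
15 | tert-butyl (3R)-3-(4-benzyloxy-3,5-dimethoxybenzyl)-2-(4-benzyloxy-3-methoxybenzyl)-4-hydroxybutanoate, both C2 epimers | OC[C@H](Cc1cc(OC)c(OCc2ccccc2)c(OC)c1)C(Cc1ccc(OCc2ccccc2)c(OC)c1)C(=O)OC(C)(C)C | intermediate
16 | (3R)-3-(4-benzyloxy-3,5-dimethoxybenzyl)-2-(4-benzyloxy-3-methoxybenzyl)-4-hydroxybutanoic acid, both C2 epimers (not isolated) | OC[C@H](Cc1cc(OC)c(OCc2ccccc2)c(OC)c1)C(Cc1ccc(OCc2ccccc2)c(OC)c1)C(=O)O | intermediate
17 | (4R)-4-(4-benzyloxy-3,5-dimethoxybenzyl)-3-(4-benzyloxy-3-methoxybenzyl)dihydrofuran-2(3H)-one, both C3 epimers | COc1cc(CC2C(=O)OC[C@@H]2Cc2cc(OC)c(OCc3ccccc3)c(OC)c2)ccc1OCc1ccccc1 | intermediate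
18 | (3R,4R)-4-(4-benzyloxy-3,5-dimethoxybenzyl)-3-(4-benzyloxy-3-methoxybenzyl)dihydrofuran-2(3H)-one, trans | COc1cc(C[C@H]2C(=O)OC[C@@H]2Cc2cc(OC)c(OCc3ccccc3)c(OC)c2)ccc1OCc1ccccc1 | intermediate
19 | (3R,4R)-4-(4-hydroxy-3,5-dimethoxybenzyl)-3-(4-hydroxy-3-methoxybenzyl)dihydrofuran-2(3H)-one, CNP0328745.1 | COc1cc(C[C@H]2C(=O)OC[C@@H]2Cc2cc(OC)c(O)c(OC)c2)ccc1O | target

**Step count**

Total step count: 11.
Longest linear sequence: 8 (steps 1–3 or 4–6, then steps 7–11).

**Steps most likely to fail**

**Step 7.**
- What may go wrong: homo-coupling of either enolate may compete with cross-coupling. Oxidation may stall, so that both partners are merely recovered after the quench. Facial selectivity may erode if bond formation runs through an unchelated imide radical.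
- Fallback, from 6 back to 18, builds the same lactone by two polar alkylations instead of one oxidative union. The sodium enolate of 6 (NaN(SiMe3)2, THF, −78 °C) is alkylated on the same open face with tert-butyl bromoacetate (Evans alkylation) to tert-butyl (3R)-4-[(S)-4-benzyl-2-oxooxazolidin-3-yl]-3-(4-benzyloxy-3,5-dimethoxybenzyl)-4-oxobutanoate F1. LiBH4 then removes the auxiliary and gives tert-butyl (3R)-3-(4-benzyloxy-3,5-dimethoxybenzyl)-4-hydroxybutanoate F2. Trifluoroacetic acid closes this to (R)-4-(4-benzyloxy-3,5-dimethoxybenzyl)dihydrofuran-2(3H)-one F3. The lithium enolate of that lactone (LiN(SiMe3)2, THF, −78 °C) is alkylated anti to the C4 substituent with 4-benzyloxy-3-methoxybenzyl bromide F4, made from commercial 4-benzyloxy-3-methoxybenzyl alcohol with PBr3. This gives 18 directly and makes steps 4–6 and 8–10 unnecessary.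

**Step 8.**
- What may go wrong: in the crowded, doubly branched imide, hydride may attack the ring carbamate carbonyl, which opens the auxiliary instead of releasing it. Early ring closure of the lithium alkoxide onto the ester, followed by further reduction, may over-reduce the molecule.
- Fallback, from 13 back to 15, separates cleavage from reduction. LiOH/H2O2 (THF/H2O, 0 °C), whose hydroperoxide anion attacks the exocyclic carbonyl even in hindered imides, gives (2R)-2-(4-benzyloxy-3,5-dimethoxybenzyl)-3-(4-benzyloxy-3-methoxybenzyl)-4-tert-butoxy-4-oxobutanoic acid F5 with recovery of 4. BH3·THF (0 °C) then reduces the free carboxylic acid in the presence of the tert-butyl ester to 15.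

**Step 9.**
- What may go wrong: the benzyl ether flanked by two methoxy groups is acid-sensitive and may be lost. The tert-butyl cation may alkylate the electron-rich rings in a Friedel–Crafts reaction.
- Fallback, from 15 back to 18, closes the ring under base instead of acid. Catalytic KOtBu in THF (0 °C → rt) turns the C5 hydroxyl into its alkoxide, which displaces tert-butoxide from the ester by acyl substitution, with no carbocation and no acid present. The liberated tert-butoxide equilibrates C3 in the same flask, so 17 is only passed through and 18 is reached in one operation. No compound outside the compound list is made (F0).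

**Further compounds**

F1 | step 7 | tert-butyl (3R)-4-[(S)-4-benzyl-2-oxooxazolidin-3-yl]-3-(4-benzyloxy-3,5-dimethoxybenzyl)-4-oxobutanoate | O=C(N1[C@@H](Cc2ccccc2)COC1=O)[C@H](Cc1cc(OC)c(OCc2ccccc2)c(OC)c1)CC(=O)OC(C)(C)C
F2 | step 7 | tert-butyl (3R)-3-(4-benzyloxy-3,5-dimethoxybenzyl)-4-hydroxybutanoate | OC[C@H](Cc1cc(OC)c(OCc2ccccc2)c(OC)c1)CC(=O)OC(C)(C)C
F3 | step 7 | (R)-4-(4-benzyloxy-3,5-dimethoxybenzyl)dihydrofuran-2(3H)-one | O=C1C[C@@H](Cc2cc(OC)c(OCc3ccccc3)c(OC)c2)CO1
F4 | step 7 | 4-benzyloxy-3-methoxybenzyl bromide | COc1cc(CBr)ccc1OCc1ccccc1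
F5 | step 8 | (2R)-2-(4-benzyloxy-3,5-dimethoxybenzyl)-3-(4-benzyloxy-3-methoxybenzyl)-4-tert-butoxy-4-oxobutanoic acid, both C3 epimers | OC(=O)[C@H](Cc1cc(OC)c(OCc2ccccc2)c(OC)c1)C(Cc1ccc(OCc2ccccc2)c(OC)c1)C(=O)OC(C)(C)C
F0 | step 9 | none | none
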